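## Analysis of the target

The target is a resveratrol trimer, C42H32O9, organised around one hexasubstituted benzene ring, ring A, whose carbons are called a1 to a6 in ring order. Ring A is fused at a2–a3 to an inner 2,3-dihydrobenzofuran (O on a3, C2 carrying 4-hydroxyphenyl, C3 on a2) and at a5–a6 to an outer 2,3-dihydrobenzofuran (O' on a5, C2' carrying 4-hydroxyphenyl, C3' on a6 carrying 3,5-dihydroxyphenyl). At a1–a2 it is fused to a seven-membered carbocycle a1–C8H2–C7H(4-hydroxyphenyl)–b6–b1–C3–a2, in which b1 and b6 are adjacent carbons of the resorcinol ring B (OH on b3 and b5); a4 is the only C–H of ring A. There are five stereocentres: C2 (S), C3 (S), C7 (S), C2' (R) and C3' (R). Both dihydrofurans are trans, and H3 and the C7 aryl group lie on the same face of the seven-membered ring, which lets that aryl group stand perpendicular to ring B, away from the b5 oxygen. The outer furan has no rigid contact with the other three centres, so its absolute sense must come from a reagent. The seven phenols are oxidation-prone and the C2–O and C2'–O bonds, benzylic to para-oxygenated aryl groups, ionise in acid; the phenols are therefore carried as methyl ethers to the last step. The synthesis is hard because ring A bears contiguous, different substituents, the medium ring holds a stereocentre with no heteroatom handle, and rings A and B are electronically alike, so late substitution of ring A cannot rest on electrophilic reactivity alone. The strategy rests on a1 (CH2) and a2 (bond to C3) being adjacent, with a2 flanked on its other side by the oxygenated a3: this is the pattern left when a 2-alkoxyaryl iodide is alkylated at its one free ortho C–H and then substituted at the ipso carbon.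

## Retrosynthetic reasoning

**25 from 24.** The seven aryl O–CH3 bonds are cut last, so that every metal-mediated step runs on ethers. 24 is the heptamethyl ether with the outer furan still cis (2'S,3'R). The boron Lewis acid that removes the methyl groups also opens and re-closes the C2'–O bond, so C2' should settle trans to the C3' aryl group in the same operation.

**24 from 23, 22 and 21.** The C2'–C3' bond is cut, not the O'–C2' bond. This puts the stereo-determining event on C3' under control of a chiral dirhodium catalyst: the diaryl carbene from diazo compound 23 (from hydrazone 22 of ketone 21) inserts into a benzylic C–H of the 4-methoxybenzyl ether on a5. The ether is thus both the protecting group of the a5 oxygen and the source of C2' with its aryl group.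

**21 from 20, 18 + 19, 16 + 17, and 15.** Ketone 21 is the oxidation product of alcohol 20, made from aldehyde 18 and Grignard reagent 19; 18 is the ether of phenol 16 with chloride 17; the a6–CHO bond of 16 is cut back to phenol 15. The a6 carbon must be a C–H during the key step, because it is next to the C–H that is palladated, so its substituent can only come afterwards. The a5 hydroxyl is the only free phenol of 15; a magnesium phenoxide formylation acts only on ring A and goes ortho to OH and para to the furan oxygen (a6) rather than between the two oxygens (a4).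

**15 from 14 and 13.** The O–C2 bond and the C3–H bond are cut, which leads to the triarylethene 14, an isomer of 15, and to its bis(methoxymethyl) ether 13. Acid must remove the two acetals, protonate C3 and let the a3 hydroxyl close on the 4-methoxybenzylic cation. Ring A wears acetals rather than methyl ethers so that its two oxygens can be freed without touching the other five.

**13 from 10 + 12.** The a1–C8 and a2–C3 bonds are cut together. This splits the tricycle into aryl iodide 12 and bromide 10, which already holds ring B, C7 with its configuration and the stilbene that becomes C3 and C2. The forward reaction is a Catellani ortho-alkylation ended by an intramolecular Heck closure.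

**10 from 9, and 9 from 7 + 8.** The C–Br bond goes back to alcohol 9, and the b1–vinyl bond to aryl bromide 7 and styrylboronic acid 8. The stilbene is introduced only after the stereocentre exists, because a copper hydride catalyst would not reliably tell a stilbene from a 1,1-diarylethene.

**7 from 6 and 5.** The C7–H and C8–O bonds are cut to the 1,1-diarylethene 5 by enantioselective copper-catalysed hydroboration (boronate 6) and oxidation. The two aryl groups differ strongly: the 4-methoxyphenyl is coplanar with the alkene, the 2,6-disubstituted ring B is twisted out of it.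

**5 from 4, 3, and 1 + 2; 12 from 11.** The methylene carbon is added to ketone 3 as a methyl nucleophile (alcohol 4) and water is lost; 3 is the Friedel–Crafts product of 1 and 2. Iodide 12 is the bis-acetal of 11.

## Alternatives that were turned down

**Alternative 1: Wolff ring contraction of a chiral-pool flavanone.**
- Disconnection: the a2–C3 bond of the inner furan.
- Forward key step: irradiation of the 3-diazochromanone A2 expels the diazo nitrogen, the ring A carbon shifts from the carbonyl carbon to C3, and the ketene is trapped as the methyl ester A1.
- For it: C2 comes enantiopure from the pool, the trans ester is the stable one, and the triflate of A1 marks a1.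
- Against it: the ester carbon is not a carbon of the target. Ring B must replace it at an epimerisable secondary centre, and C8, C7 and the seven-membered ring are still to be made. The 2-arylchromanone can also racemise at C2 by ring opening under the basic conditions of diazo transfer.
- Comparison: alternative 1 is stronger on C2 and on the C3/C7 relation, since C7 would be formed last, as in the likely natural order, whereas here C3 is formed after C7 and depends on step 8. In exchange, the chosen route brings ring B, C7 and the C2 carbon with its aryl group into the molecule before the ring closure and forms both ring A C–C bonds in one step, which is shorter.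

**Alternative 2: palladium oxypalladation–arylation cascade.**
- Disconnection: O–C2 of the inner furan and C3–b1.
- Forward key step: a zerovalent palladium catalyst adds to the ring B bromide of alkynylphenol A4, the phenoxide attacks the bound alkyne, and reductive elimination joins C3 to b1, giving benzofuran A3.
- For it: two rings in one step, and ring A needs no late functionalisation because the outer furan is already in place.
- Against it: in A3, C2=C3 is part of an aromatic furan inside the cycloheptene. It must be reduced to the trans dihydrofuran with H3 syn to the C7 aryl group, whereas hydrogenation adds cis and from the open face, and 2,3-diarylbenzofurans resist reduction. The medium ring is closed late, on the most valuable intermediate.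
- Comparison: alternative 2 is stronger in sparing steps 9 to 12. The chosen route offers an inner ring at the right oxidation level (13 needs only a proton to become 15) and a ring closure on simple fragments.

**Alternative 3: aryne insertion into an indanone.**
- Disconnection: b1–C3 and b6–C7.
- Forward key step: fluoride releases aryne A7, which inserts into the C1–C2 bond of indanone keto ester A6. The enolate carbon adds to the aryne carbon remote from the methoxy group, the aryl anion closes on the ketone, and fragmentation gives the seven-membered keto ester A5.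
- For it: metal-free, regiochemistry fixed by the methoxy group, outer furan already present.
- Against it: A5 has a ketone where C7 needs H and an aryl group, and an ester where C3 needs the C2(aryl)–O unit. C7, C3 and C2 would therefore all be set afterwards by substrate control, with C3 epimerisable while the carbonyl groups remain, and A6 is itself a long synthesis.
- Comparison: alternative 3 is equal or stronger in the certainty of the bond-forming event and again needs no late work on ring A. The chosen strategy delivers C7 with its aryl group and configuration from a catalytic step before the ring is made, and far less functional-group repair follows the key step.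

Key step: step 7

Assumption: (R)-DTBM-SEGPHOS in step 3 is taken to be the antipode that gives the configuration drawn; if it induces the opposite sense, its mirror-image form is used and nothing else changes. For Rh2(PTAD)4 in step 14, the antipode that gives the configuration drawn is not assigned in advance.

## Route

Step 1
Reactants: 1 1-bromo-3,5-dimethoxybenzene; 2 4-methoxybenzoyl chloride
Product: 3 (2-bromo-4,6-dimethoxyphenyl)(4-methoxyphenyl)methanone
Conditions: SnCl4 (1.1 equiv), CH2Cl2, 0 °C to rt
Reagents that add atoms: none
Why: Friedel–Crafts acylation; attack para to one methoxy group and ortho to the other (next to Br) is preferred over the position between the two methoxy groups, as in formylations of 1, and SnCl4 avoids the ortho-demethylation seen with stronger Lewis acids.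

Step 2
Reactants: 3
Product: 5 1-bromo-3,5-dimethoxy-2-[1-(4-methoxyphenyl)ethenyl]benzene, via tertiary alcohol 4 (not isolated)
Conditions: MeMgBr, THF, 0 °C to rt; NH4Cl work-up; then TsOH·H2O (cat.), toluene, 60 °C
Reagents that add atoms: methylmagnesium bromide, C[Mg]Br
Why: Grignard addition to a non-enolisable diaryl ketone, then E1 dehydration of the doubly benzylic tertiary alcohol; the twisted 2,6-disubstituted ring slows acid dimerisation of the alkene.

Step 3
Reactants: 5
Product: 7 (2S)-2-(2-bromo-4,6-dimethoxyphenyl)-2-(4-methoxyphenyl)ethanol, via pinacol boronate 6 (not isolated)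
Conditions: CuCl (5 mol%), (R)-DTBM-SEGPHOS (5.5 mol%), KOtBu (10 mol%), HBpin, toluene, rt; then NaOH, H2O2, THF/H2O, 0 °C
Reagents that add atoms: hydrogen peroxide, OO; pinacolborane, CC1(C)OBOC1(C)C (its boron is in 6 only)
Why: Enantioselective copper hydride hydroboration of a 1,1-disubstituted aryl alkene, copper going to CH2 and hydride to C7, then oxidation with retention; the face is chosen by the ligand, which reads the flat 4-methoxyphenyl against the twisted ring B, and the aryl bromide is inert to copper hydride.

Step 4
Reactants: 7; 8 (E)-[2-(4-methoxyphenyl)ethenyl]boronic acid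
Product: 9 (2S)-2-{2,4-dimethoxy-6-[(E)-2-(4-methoxyphenyl)ethenyl]phenyl}-2-(4-methoxyphenyl)ethanol
Conditions: Pd(OAc)2 (3 mol%), SPhos (6 mol%), K3PO4, toluene/H2O, 80 °C
Reagents that add atoms: none
Why: Suzuki–Miyaura coupling of a hindered aryl bromide with an alkenylboronic acid, with retention of the E geometry; the free alcohol and the C7 stereocentre are not affected.

Step 5
Reactants: 9
Product: 10 2-[(1S)-2-bromo-1-(4-methoxyphenyl)ethyl]-1,5-dimethoxy-3-[(E)-2-(4-methoxyphenyl)ethenyl]benzene
Conditions: CBr4, PPh3, CH2Cl2, 0 °C
Reagents that add atoms: carbon tetrabromide, BrC(Br)(Br)Br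
Why: Appel bromination of a primary alcohol under neutral, cold conditions, chosen to keep aryl participation (1,2-shift) and elimination at bay; C7 is not a reacting centre.

Step 6
Reactants: 11 4-iodobenzene-1,3-diol
Product: 12 1-iodo-2,4-bis(methoxymethoxy)benzene
Conditions: MOMCl, iPr2NEt, CH2Cl2, 0 °C to rt
Reagents that add atoms: chloromethyl methyl ether, COCCl
Why: Standard acetal protection of both phenols; the acetals survive carbonate at 85 °C and can later be removed without touching methyl ethers.

Step 7
Reactants: 10; 12 (1.5 equiv)
Product: 13 (10S)-7,9-dimethoxy-5-[(E)-(4-methoxyphenyl)methylidene]-10-(4-methoxyphenyl)-2,4-bis(methoxymethoxy)-10,11-dihydro-5H-dibenzo[a,d][7]annulene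
Conditions: Pd(OAc)2 (10 mol%), P(2-furyl)3 (22 mol%), norbornene (2 equiv), Cs2CO3 (3 equiv), MeCN, 85 °C
Reagents that add atoms: none
Why: Catellani ortho-alkylation ended by an intramolecular Heck reaction, the known annulation of aryl iodides with alkyl halides that carry a tethered alkene. Zerovalent palladium adds to the C–I bond of 12, norbornene inserts, and carbonate-assisted palladation of the only free ortho C–H (a1) gives a five-membered palladacycle; bromide 10 adds at CH2 to give tetravalent palladium, reductive elimination forms the a1–C8 bond, and the now doubly ortho-substituted aryl group expels norbornene. The divalent arylpalladium at a2 then inserts the stilbene by 7-exo-trig syn-carbopalladation at the carbon attached to ring B, which forms the a2–C3 bond and the seven-membered ring; bond rotation and syn β-hydride elimination give the triarylethene and return zerovalent palladium. No stereocentre is created: C7 comes in with 10 and is not involved, and the E geometry (anisyl cis to ring B) follows from syn insertion and syn elimination on the E-stilbene and has no later consequence. Mono-alkylation is secured by the a3 methoxymethoxy group, which blocks the second ortho position; 7-exo over 8-endo closure is secured by the tether length and the benzylic palladium it produces. The demanding selectivity is oxidative addition of the β-branched bromide against its base-induced loss of HBr, which is why 12 and not 10 is used in excess and the carbonate is kept heterogeneous in MeCN.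

Step 8
Reactants: 13
Product: 15 (2S,3S,7S) inner trans-dihydrobenzofuran phenol (free OH on a5; H on a6), via resorcinol 14 (not isolated)
Conditions: 3 M HCl, MeOH/THF, 45 °C; evaporate; then TFA, CH2Cl2 (5 mM), rt to 40 °C until the isomer ratio is constant
Reagents that add atoms: none
Why: Acetal cleavage, then Brønsted acid hydroalkoxylation of an ortho-hydroxy triarylethene: protonation at C3 gives the 4-methoxybenzylic cation at C2, which the a3 hydroxyl traps in a 5-ring closure. Both bonds form reversibly (C2–O ionisation; proton loss back to 14), so C2 should end trans to ring B and C3 should end with H3 syn to the C7 aryl group, the isomer in which that aryl stays perpendicular to ring B and clear of the b5 methoxy group.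

Step 9
Reactants: 15
Product: 16 (2S,3S,7S) salicylaldehyde: 15 bearing CHO on a6
Conditions: MgCl2, Et3N, (CH2O)n, MeCN, reflux; dilute citric acid work-up
Reagents that add atoms: paraformaldehyde, as formaldehyde C=O
Why: Casnati–Skattebøl ortho-formylation through the magnesium phenoxide, which confines the reaction to ring A; of the two ortho positions, a6 (para to the furan oxygen, next to CH2) is expected over a4 (between two oxygens), as in formylations of orcinol-type phenols.

Step 10
Reactants: 16; 17 4-methoxybenzyl chloride
Product: 18 (2S,3S,7S) aldehyde 4-methoxybenzyl ether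
Conditions: K2CO3, NaI (cat.), DMF, 50 °C
Reagents that add atoms: none
Why: Williamson etherification of the only phenol; the benzyl CH2 introduced here is the future C2'.

Step 11
Reactants: 18; 19 (3,5-dimethoxyphenyl)magnesium bromide
Product: 20 (2S,3S,7S) diarylmethanol (both carbinol epimers)
Conditions: THF, −20 °C to rt; NH4Cl work-up
Reagents that add atoms: none
Why: Grignard addition to a non-enolisable aryl aldehyde; the new carbinol centre is removed in the next step.

Step 12
Reactants: 20
Product: 21 (2S,3S,7S) diaryl ketone: a6–C(=O)–(3,5-dimethoxyphenyl)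
Conditions: Dess–Martin periodinane, NaHCO3, CH2Cl2, rt
Reagents that add atoms: none
Why: Buffered hypervalent iodine oxidation of a diarylmethanol; the electron-rich arenes and the acid-sensitive benzylic ethers are not attacked.

Step 13
Reactants: 21
Product: 22 (2S,3S,7S) hydrazone of 21
Conditions: N2H4·H2O (excess), AcOH (cat.), EtOH, 90 °C, sealed tube
Reagents that add atoms: hydrazine hydrate, as hydrazine NN
Why: Condensation of a diaryl ketone with hydrazine; excess reagent and heat are needed for the di-ortho-substituted carbonyl and suppress azine formation.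

Step 14
Reactants: 22
Product: 24 (2S,3S,7S,2'S,3'R) heptamethyl ether having the outer dihydrofuran cis, via diaryldiazomethane 23 (not isolated)
Conditions: MnO2, CH2Cl2, 0 °C, filter; then Rh2(PTAD)4 (1 mol%, the enantiomer giving 3'R), CH2Cl2, 0 °C
Reagents that add atoms: none
Why: Oxidation of the hydrazone to the diaryldiazomethane, then enantioselective intramolecular C–H insertion of the donor/donor rhodium carbene into the benzylic ether C–H (5-ring), a known route to 2,3-diaryl-2,3-dihydrobenzofurans. The catalyst sets C3' (R), overriding the remote resident centres, and the insertion is expected to give the 2',3'-cis isomer; insertion into C7–H would need a strained indane and is not expected.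

Step 15
Reactants: 24
Product: 25 target heptaphenol (2S,3S,7S,2'R,3'R)
Conditions: BBr3 (excess), CH2Cl2, −78 to 0 °C; MeOH then H2O quench
Reagents that add atoms: none
Why: Lewis acid cleavage of all seven aryl methyl ethers; under the same conditions the C2'–O bond ionises to the para-oxygenated benzylic cation and re-closes, so C2' should epimerise to the trans arrangement while C3', C3 and C7, which bear no leaving group, stay fixed; the low temperature is kept so that proton loss from the open cation does not compete.

## Compound list

1 | 1-bromo-3,5-dimethoxybenzene | COc1cc(Br)cc(OC)c1 | starting material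
2 | 4-methoxybenzoyl chloride | COc1ccc(C(=O)Cl)cc1 | starting material
3 | (2-bromo-4,6-dimethoxyphenyl)(4-methoxyphenyl)methanone | COc1ccc(C(=O)c2c(Br)cc(OC)cc2OC)cc1 | intermediate
4 | 1-(2-bromo-4,6-dimethoxyphenyl)-1-(4-methoxyphenyl)ethanol (racemic) | COc1ccc(C(C)(O)c2c(Br)cc(OC)cc2OC)cc1 | intermediate (not isolated)
5 | 1-bromo-3,5-dimethoxy-2-[1-(4-methoxyphenyl)ethenyl]benzene | C=C(c1ccc(OC)cc1)c1c(Br)cc(OC)cc1OC | intermediate
6 | 2-[(2S)-2-(2-bromo-4,6-dimethoxyphenyl)-2-(4-methoxyphenyl)ethyl]-4,4,5,5-tetramethyl-1,3,2-dioxaborolane | COc1ccc([C@@H](c2c(Br)cc(OC)cc2OC)CB2OC(C)(C)C(C)(C)O2)cc1 | intermediate (not isolated)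
7 | (2S)-2-(2-bromo-4,6-dimethoxyphenyl)-2-(4-methoxyphenyl)ethanol | COc1ccc([C@@H](c2c(Br)cc(OC)cc2OC)CO)cc1 | intermediate
8 | (E)-[2-(4-methoxyphenyl)ethenyl]boronic acid | COc1ccc(/C=C/B(O)O)cc1 | starting material
9 | (2S)-2-{2,4-dimethoxy-6-[(E)-2-(4-methoxyphenyl)ethenyl]phenyl}-2-(4-methoxyphenyl)ethanol | COc1ccc([C@@H](c2c(OC)cc(OC)cc2/C=C/c2ccc(OC)cc2)CO)cc1 | intermediate
10 | 2-[(1S)-2-bromo-1-(4-methoxyphenyl)ethyl]-1,5-dimethoxy-3-[(E)-2-(4-methoxyphenyl)ethenyl]benzene | COc1ccc([C@@H](c2c(OC)cc(OC)cc2/C=C/c2ccc(OC)cc2)CBr)cc1 | intermediate
11 | 4-iodobenzene-1,3-diol (4-iodoresorcinol) | Oc1ccc(I)c(O)c1 | starting material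
12 | 1-iodo-2,4-bis(methoxymethoxy)benzene | COCOc1ccc(I)c(OCOC)c1 | intermediate
13 | (10S)-7,9-dimethoxy-5-[(E)-(4-methoxyphenyl)methylidene]-10-(4-methoxyphenyl)-2,4-bis(methoxymethoxy)-10,11-dihydro-5H-dibenzo[a,d][7]annulene (annulene C10 is C7, C5 is the future C3) | COc1ccc([C@@H]2Cc3cc(OCOC)cc(OCOC)c3/C(=C/c3ccc(OC)cc3)c3cc(OC)cc(OC)c32)cc1 | intermediate
14 | (10S)-7,9-dimethoxy-5-[(E)-(4-methoxyphenyl)methylidene]-10-(4-methoxyphenyl)-10,11-dihydro-5H-dibenzo[a,d][7]annulene-2,4-diol | COc1ccc([C@@H]2Cc3cc(O)cc(O)c3/C(=C/c3ccc(OC)cc3)c3cc(OC)cc(OC)c32)cc1 | intermediate (not isolated)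
15 | (2S,3S,7S)-phenol: 14 closed from the a3 oxygen to the former benzylidene carbon (C2), H on C3; trans-2-(4-methoxyphenyl)-2,3-dihydrobenzofuran fused at a2–a3 whose C3 is the diaryl carbon of the seven-membered ring; OH on a5, H on a6; ring B 3,5-dimethoxy; C7 4-methoxyphenyl | COc1ccc([C@@H]2Cc3c4c(cc(O)c3)O[C@H](c3ccc(OC)cc3)[C@H]4c3cc(OC)cc(OC)c32)cc1 | intermediate
16 | (2S,3S,7S)-aldehyde: 15 with CHO on a6, ortho to the a5 hydroxyl | COc1ccc([C@@H]2Cc3c4c(cc(O)c3C=O)O[C@H](c3ccc(OC)cc3)[C@H]4c3cc(OC)cc(OC)c32)cc1 | intermediate
17 | 1-(chloromethyl)-4-methoxybenzene (4-methoxybenzyl chloride) | COc1ccc(CCl)cc1 | starting material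
18 | (2S,3S,7S)-aldehyde ether: 16 with the a5 oxygen as 4-methoxybenzyl ether | COc1ccc([C@@H]2Cc3c4c(cc(OCc5ccc(OC)cc5)c3C=O)O[C@H](c3ccc(OC)cc3)[C@H]4c3cc(OC)cc(OC)c32)cc1 | intermediate
19 | (3,5-dimethoxyphenyl)magnesium bromide | COc1cc(OC)cc([Mg]Br)c1 | starting material
20 | (2S,3S,7S)-diarylmethanol: 18 with CH(OH)(3,5-dimethoxyphenyl) on a6, both carbinol epimers | COc1ccc([C@@H]2Cc3c4c(cc(OCc5ccc(OC)cc5)c3C(O)c3cc(OC)cc(OC)c3)O[C@H](c3ccc(OC)cc3)[C@H]4c3cc(OC)cc(OC)c32)cc1 | intermediate
21 | (2S,3S,7S)-ketone: a6–C(=O)–(3,5-dimethoxyphenyl), a5 4-methoxybenzyl ether | COc1ccc([C@@H]2Cc3c4c(cc(OCc5ccc(OC)cc5)c3C(=O)c3cc(OC)cc(OC)c3)O[C@H](c3ccc(OC)cc3)[C@H]4c3cc(OC)cc(OC)c32)cc1 | intermediate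
22 | (2S,3S,7S)-hydrazone of 21 (C=N–NH2, either geometry) | COc1ccc([C@@H]2Cc3c4c(cc(OCc5ccc(OC)cc5)c3C(=NN)c3cc(OC)cc(OC)c3)O[C@H](c3ccc(OC)cc3)[C@H]4c3cc(OC)cc(OC)c32)cc1 | intermediate
23 | (2S,3S,7S)-diaryldiazomethane: a6–C(=N2)–(3,5-dimethoxyphenyl) | COc1ccc([C@@H]2Cc3c4c(cc(OCc5ccc(OC)cc5)c3C(=[N+]=[N-])c3cc(OC)cc(OC)c3)O[C@H](c3ccc(OC)cc3)[C@H]4c3cc(OC)cc(OC)c32)cc1 | intermediate (not isolated)
24 | (2S,3S,7S,2'S,3'R)-heptamethyl ether of the 2'-epimer of the target (outer dihydrofuran cis, inner trans) | COc1ccc([C@@H]2Cc3c4c(cc5c3[C@@H](c3cc(OC)cc(OC)c3)[C@@H](c3ccc(OC)cc3)O5)O[C@H](c3ccc(OC)cc3)[C@H]4c3cc(OC)cc(OC)c32)cc1 | intermediate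
25 | target, (2S,3S,7S,2'R,3'R)-heptaphenol | Oc1ccc([C@@H]2Cc3c4c(cc5c3[C@@H](c3cc(O)cc(O)c3)[C@H](c3ccc(O)cc3)O5)O[C@H](c3ccc(O)cc3)[C@H]4c3cc(O)cc(O)c32)cc1 | target

## Step count and least certain steps

Total: 15 steps. Longest linear sequence: 14 steps (steps 1–5 and 7–15); step 6 is a one-step side branch.

**Step 7 (key step).** The most likely failure is loss of HBr from 10 to the 1,1-diarylethene under carbonate at 85 °C, outrunning the slow SN2-type addition of this β-branched bromide to the palladacycle, so that 12 is consumed in norbornene-derived side products. The fallback makes the two bonds one after the other, setting out from 10 and returning at 13. Purchased 5-iodoresorcinol is protected with MOMCl/iPr2NEt to 1-iodo-3,5-bis(methoxymethoxy)benzene F1, which NBS in MeCN brominates ortho to iodine and para to an acetal oxygen to give 2-bromo-1-iodo-3,5-bis(methoxymethoxy)benzene F2. Bromide 10 is converted with activated zinc and LiCl in THF into the alkylzinc bromide F3, and Negishi coupling (Pd(OAc)2, CPhos, THF, rt) at the C–I bond of F2 gives the aryl bromide F4. An ordinary intramolecular Heck reaction of F4 (Pd(OAc)2, P(o-tol)3, Et3N, DMF, 100 °C) closes the seven-membered ring to 13.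

**Step 8.** The proton may go to the benzylidene CH and not to C3, giving the cation stabilised by the dihydroxy ring A, which can alkylate a second molecule before the productive path is taken. The configuration at C3 may also be frozen under kinetic control with the proton delivered anti to the C7 aryl group. The fallback replaces proton transfer by hydride delivery, setting out from 13 and returning at 15. Hydroboration of 13 (BH3·THF, then NaOH/H2O2) puts boron on the less substituted alkene carbon and hydrogen on C3 by syn addition, giving the secondary 4-methoxybenzylic alcohol F5; HCl in MeOH then removes the acetals and closes the furan by ionisation of the carbinol, giving 15 with the trans ring. No cation is ever formed at C3 in this sequence, and C3 is then fixed by the face of borane approach rather than by proton transfer.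

**Step 14.** Oxidation of the hindered hydrazone may be slow, with azine formation or carbene dimerisation taking over, or the catalyst may be mismatched with the resident stereocentres so that selectivity at C3' is poor. The fallback sets out from 21 and comes back at 25 through step 15. Purchased 4-methoxybenzylmagnesium chloride is added to 21 to give the tertiary alcohol F6. TFA with anisole in CH2Cl2 removes the 4-methoxybenzyl ether, dehydrates the alcohol and closes the outer ring by the same hydroalkoxylation as in step 8. This gives the all-trans heptamethyl ether F7 together with its (2'S,3'S) diastereomer, which are separated by chromatography; F7 takes the place of 24 in step 15.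

**Step 3.** The enantioselectivity may be insufficient, since hydrocupration of this very hindered 1,1-diarylethene is slow and a background, unselective pathway could compete. The fallback is a resolution, setting out from 5 and returning at 7. Hydroboration with 9-BBN and oxidation give the racemic alcohol F8; esterification with purchased (S)-2-methoxy-2-phenylacetic acid (DCC, DMAP) gives two diastereomeric esters that are separated by chromatography, and the ester of the (S)-alcohol, F9, is hydrolysed with LiOH to 7.

## Further compounds

F1 | step 7 | 1-iodo-3,5-bis(methoxymethoxy)benzene | COCOc1cc(I)cc(OCOC)c1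
F2 | step 7 | 2-bromo-1-iodo-3,5-bis(methoxymethoxy)benzene | COCOc1cc(I)c(Br)c(OCOC)c1
F3 | step 7 | {(2S)-2-{2,4-dimethoxy-6-[(E)-2-(4-methoxyphenyl)ethenyl]phenyl}-2-(4-methoxyphenyl)ethyl}zinc bromide | COc1ccc([C@@H](c2c(OC)cc(OC)cc2/C=C/c2ccc(OC)cc2)C[Zn]Br)cc1
F4 | step 7 | 2-bromo-1-{(2S)-2-{2,4-dimethoxy-6-[(E)-2-(4-methoxyphenyl)ethenyl]phenyl}-2-(4-methoxyphenyl)ethyl}-3,5-bis(methoxymethoxy)benzene | COc1ccc([C@@H](c2c(OC)cc(OC)cc2/C=C/c2ccc(OC)cc2)Cc2cc(OCOC)cc(OCOC)c2Br)cc1
F5 | step 8 | hydroboration product of 13: H on C3 (configuration as in 15), CH(OH)(4-methoxyphenyl) on C3 by syn addition, ring A still bis(methoxymethyl) ether | COc1ccc([C@@H]2Cc3cc(OCOC)cc(OCOC)c3[C@@H]([C@H](O)c3ccc(OC)cc3)c3cc(OC)cc(OC)c32)cc1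
F6 | step 14 | tertiary alcohol from 21: a6–C(OH)(3,5-dimethoxyphenyl)(CH2–4-methoxyphenyl), both carbinol epimers | COc1ccc([C@@H]2Cc3c4c(cc(OCc5ccc(OC)cc5)c3C(O)(Cc5ccc(OC)cc5)c3cc(OC)cc(OC)c3)O[C@H](c3ccc(OC)cc3)[C@H]4c3cc(OC)cc(OC)c32)cc1
F7 | step 14 | (2S,3S,7S,2'R,3'R)-heptamethyl ether of the target (both dihydrofurans trans) | COc1ccc([C@@H]2Cc3c4c(cc5c3[C@@H](c3cc(OC)cc(OC)c3)[C@H](c3ccc(OC)cc3)O5)O[C@H](c3ccc(OC)cc3)[C@H]4c3cc(OC)cc(OC)c32)cc1
F8 | step 3 | racemic 2-(2-bromo-4,6-dimethoxyphenyl)-2-(4-methoxyphenyl)ethanol | COc1ccc(C(c2c(Br)cc(OC)cc2OC)CO)cc1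
F9 | step 3 | (2S)-2-(2-bromo-4,6-dimethoxyphenyl)-2-(4-methoxyphenyl)ethyl (2S)-2-methoxy-2-phenylacetate | COc1ccc([C@@H](c2c(Br)cc(OC)cc2OC)COC(=O)[C@@H](OC)c2ccccc2)cc1
A1 | alternative 1 | methyl trans-6-methoxy-2-(4-methoxyphenyl)-4-(trifluoromethylsulfonyloxy)-2,3-dihydrobenzofuran-3-carboxylate | COc1ccc([C@H]2Oc3cc(OC)cc(OS(=O)(=O)C(F)(F)F)c3[C@@H]2C(=O)OC)cc1
A2 | alternative 1 | 3-diazo-7-methoxy-2-(4-methoxyphenyl)-4-oxochroman-5-yl trifluoromethanesulfonate | COc1ccc([C@H]2Oc3cc(OC)cc(OS(=O)(=O)C(F)(F)F)c3C(=O)C2=[N+]=[N-])cc1
A3 | alternative 2 | benzofuran analogue of the target heptamethyl ether (inner furan unsaturated) | COc1ccc([C@@H]2Cc3c4c(cc5c3[C@@H](c3cc(OC)cc(OC)c3)[C@H](c3ccc(OC)cc3)O5)oc(-c3ccc(OC)cc3)c4-c3cc(OC)cc(OC)c32)cc1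
A4 | alternative 2 | ortho-alkynylphenol carrying the outer dihydrofuran and the (S)-2-(2-bromo-4,6-dimethoxyphenyl)-2-(4-methoxyphenyl)ethyl chain on a1 | COc1ccc(C#Cc2c(O)cc3c(c2C[C@@H](c2ccc(OC)cc2)c2c(Br)cc(OC)cc2OC)[C@@H](c2cc(OC)cc(OC)c2)[C@H](c2ccc(OC)cc2)O3)cc1
A5 | alternative 3 | dibenzocycloheptenone keto ester with ketone at the future C7 and methyl ester at the future C3 | O=C1Cc2c(c(OC)cc3c2[C@@H](c2cc(OC)cc(OC)c2)[C@H](c2ccc(OC)cc2)O3)C(C(=O)OC)c2cc(OC)cc(OC)c21
A6 | alternative 3 | ring A 2-indanone-1-carboxylate (methyl ester) fused to the outer dihydrofuran | O=C1Cc2c(c(OC)cc3c2[C@@H](c2cc(OC)cc(OC)c2)[C@H](c2ccc(OC)cc2)O3)C1C(=O)OC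
A7 | alternative 3 | 3,5-dimethoxybenzyne | COC1=CC(OC)=CC#C1
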